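**Structural features**

The target is an isoflavone: benzo ring A is fused to pyranone ring C in a chromen-4-one, and a separate benzene ring B is attached through C1' to C3. It has no stereocentre and no stereodefined double bond, so every difficulty is constitutional. Ring A carries hydroxyls at C5 and C7, the C5 hydroxyl being chelated to the C4 carbonyl. Ring B is pentasubstituted, with hydroxyls at C2' and C4', a methoxyl at C5' and a 3-hydroxy-3-methylbutyl chain at C3' wedged between the two phenols. That chain is the most fragile element: under protic or Lewis acid the tertiary alcohol ionizes and is captured by a neighbouring phenol to give a 2,2-dimethylchroman, so acid must be excluded once O2' or O4' is free. Ring B is also a hydroquinone monoether (O2' para to O5') that oxidizes easily as a phenoxide in air, and the chromone is opened by nucleophiles at C2 and can be reduced at C2=C3. The real problems are the regiodefined assembly of five contiguous substituents on ring B, with one oxygen out of five set apart as a methyl ether, and the order of unmasking at the end. The key step exploits the fact that C5, C6, C7 and C8 of ring A form a 1,3-dioxygenated four-carbon bridge between C4a and C8a. A methyl group on C8a and a 3-oxopropanoate arm on C4a of a monocyclic 4-pyranone supply exactly these atoms, so forming C7–C8 creates ring A.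

**Logic of the disconnections**

20 ⇒ 19. The two O–CH2Ph bonds at O2' and O4' are cut last. Hydrogenolysis is neutral, and the phenol/tertiary alcohol/phenol triad should meet neither acid (chroman closure) nor base with air (oxidation of ring B). The gain is that ring B stays masked through every basic step. The forward step must cleave aryl benzyl ethers before C2=C3 is touched.

19 ⇒ 18. The O–Si bond of the tertiary silyl ether is cut. The alcohol has to be masked during acid chloride formation and the strong-base steps. Releasing it while O2' and O4' are still benzylated means no phenol is available for ring closure onto the chain. The forward step needs fluoride to reach a hindered silicon in a molecule that carries two acidic phenols.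

18 ⇒ 17 (key disconnection). The C7–C8 bond of ring A is cut. C8 becomes a methyl group on C8a and C7 the ester carbon of a 3-oxopropanoate arm on C4a of a monocyclic 4-pyranone that already holds ring B. The gain is large: ring A with both hydroxyls in place and unprotected is reduced to an acyclic triacetate unit, and no phloroglucinol chemistry is needed. The forward step demands that the vinylogous methyl carbanion acylate the ester while the pyranone stays closed, because only in the closed ring is C7–C8 the sole ring-forming C–C bond within reach.

17 ⇒ 13 + 14. The pyranone is cut at C4–C4a (acyl C–C bond) and at O1–C2 (enol ether C–O bond), isoflavone numbering. C4a is the central carbon of the 1,3-diketone of 14 and therefore the natural nucleophile toward an acyl donor. C2 is a formyl-level carbon that can carry a methoxyl leaving group in 13. The pieces are ring B with C2, C3 and C4 attached, and all carbons of ring A in one commercial chain. The forward step needs carbon acylation at the diketone position and closure through an enol oxygen; both are forgiving, since the isomeric pyranones fold to the same chromone.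

13 ⇒ 12 ⇒ 9 + 10. After the acid/ester interchange, the C2=C3 double bond is cut, so that C2 comes from 10 by formylation of the arylacetate α-carbon, the only enolizable position of 9. The forward steps need O-methylation of the formyl enolate and an ester hydrolysis that does not displace the vinylic methoxyl.

9 ⇒ 5 + 7 (through 8). The C3'–CH2 bond between ring B and its side chain is cut. The two flanking oxygens make C3' the one position that iodination reaches, and an sp2–sp3 coupling brings in the chain complete, at the right oxidation level and already protected. The forward step must couple at an iodide flanked by two benzyloxy groups.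

7 ⇒ 6. The O–Si bond is cut; 6 is a bulk chemical that holds all five carbons of the chain.

5 ⇒ 4 ⇒ 3. The bond between the benzylic CH2 and the ester carbon is cut, so the arylacetate comes from the aldehyde by a one-carbon homologation. The aldehyde is the group that blocked C1' during iodination and is exactly one carbon short. The acidic methanolysis in this sequence must precede attachment of the acid-sensitive chain, which fixes the order of steps.

3 ⇒ 2 ⇒ 1. The two O–CH2Ph bonds and then the C3'–I bond are cut. In 1 the methoxyl already marks O5' and the formyl group marks C1'. C3' is the only ring position ortho to both hydroxyls, so iodination has one site to go to.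

**Other disconnections considered**

Alternative 1: The cut is C2=C3 of ring C. In the forward direction the acyl(aryl)phosphorane A1, which carries a formate ester on the ortho oxygen of ring A, would be heated so that the ylide carbon (C3) adds to the formate carbonyl. The oxaphosphetane would then collapse to the fully protected isoflavone A2.
- In favour: ring A is taken ready-made from a phloroglucinol-derived benzoate, intramolecular ester olefination is an established way to chromones, and the conditions are neutral.
- Against: the ylide carbon is stabilized by the ketone and carries an aryl group with two ortho substituents, so it is a weak and hindered nucleophile. The aryl formate is a labile formyl donor that can be lost or transferred between molecules. A1 must be built by acylating a ring B benzylic ylide with a ring A salicyloyl donor and then formylating oxygen in competition with the ylide carbon.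
- Comparison: on structure the two plans are equal in fixing the C3–C1' bond before ring closure. The alternative is the better on certainty of the ring A pattern; the chosen plan is the better on protecting groups (two benzyl ethers in 18 against four in A2). On mechanism the alternative is the better, because it rests on a known reaction class while the chosen step is new; its substrate, however, sits at the unreactive end of that class. On step economy the two are about equal, since ring B would still come from 3 and the endgame is the same.

Alternative 2: Three bonds of ring B are cut (C5'–C6', C1'–C2', C2'–C3'). The α-alkoxyalkenyl methoxycarbene complex A3 of zerovalent chromium would combine with the 3-ethynylchromone A4 and one CO ligand. Electrocyclization and tautomerization would give the 2'-phenol A5 after decomplexation in air.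
- In favour: this is the most convergent plan. The mechanism dictates the substitution pattern of ring B: the carbene carbon becomes C5' with its methoxyl, the CO carbon becomes C2' with a free hydroxyl, and the alkyne substituent ends ortho to that hydroxyl. The five oxygens are thus differentiated without relying on a particular aromatic starting material.
- Against: the chromium reagent is stoichiometric. A4 is an electron-poor alkyne conjugated to a Michael acceptor, the situation in which benzannulation tends to lose to cyclopentannulation and furan formation. A3 needs a geometrically defined α-alkoxyvinyl metal precursor. The methoxymethyl ether on O4' must finally be removed with acid directly beside the tertiary-alcohol chain, which invites chroman formation.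
- Comparison: on structure it is the better in convergence and in the built-in regiochemistry of ring B. On mechanism it is the better in precedent. On step economy it is about equal once the syntheses of A3 and A4 are counted. It is the worse in the endgame, where the chosen plan needs no acid at all.

Alternative 3: The cuts are O1–C8a and C4–C4a. The silyl triflate A6 would release the 3,5-bis(benzyloxy)aryne A7 with CsF. The enolate oxygen of the hydroxyacrylate A8 (the conjugate acid of intermediate 11 of the chosen route) would add to the aryne carbon remote from the neighbouring benzyloxy group. The aryl anion, ortho to that group, would then acylate on the ester to give the protected isoflavone A9.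
- In favour: the polarity of the aryne matches the required orientation, and ring B leaves the chosen route three steps early (no methylation, hydrolysis or acid chloride). On step economy of the ring B branch this alternative is the better.
- Against: A6 itself needs four to five steps from a phloroglucinol ether. Enolates of 1,3-dicarbonyl type tend to attack arynes through carbon and then insert into the C–C bond, and the aryl anion can be protonated before it reaches the ester. The formyl ester may also deformylate under fluoride.
- Comparison: on structure the plans are equal, since ring C closes with ring B in place. On mechanism the alternative is closer to known aryne annulations and so somewhat better in precedent, but it carries an O- versus C-arylation problem that the chosen intramolecular closure does not have. On overall length the two are about equal, with four benzyl ethers to remove at the end.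

Key step: step 10

Assumption (remark on the chemistry): 1 and 14 are taken as catalogue chemicals; the acrylate unit of 12, 13, 15 and 16 is written as the E isomer that formylation–O-methylation delivers, and this geometry is erased when the pyranone closes.

Abbreviation used in names: Ar = 2,4-bis(benzyloxy)-3-(3-{[tert-butyl(dimethyl)silyl]oxy}-3-methylbutyl)-5-methoxyphenyl.

**Route**

Step 1
Reactants: 1 2,4-dihydroxy-5-methoxybenzaldehyde
Product: 2 2,4-dihydroxy-3-iodo-5-methoxybenzaldehyde
Conditions: N-iodosuccinimide, DMF, 0 °C → rt
Reagents that add atoms: N-iodosuccinimide, O=C1CCC(=O)N1I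
Why: Electrophilic aromatic iodination; C3 is ortho to both hydroxyls, C5 is blocked by the methoxyl and C6 is deactivated by the adjacent formyl group, so one position is open.

Step 2
Reactants: 2 2,4-dihydroxy-3-iodo-5-methoxybenzaldehyde
Product: 3 2,4-bis(benzyloxy)-3-iodo-5-methoxybenzaldehyde
Conditions: BnBr, K2CO3, DMF, 60 °C
Reagents that add atoms: benzyl bromide, BrCc1ccccc1
Why: Williamson etherification; the chelated and flanked 2-hydroxyl reacts more slowly, hence excess bromide and warming, and the aldehyde has no enolizable position.

Step 3
Reactants: 3 2,4-bis(benzyloxy)-3-iodo-5-methoxybenzaldehyde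
Product: 4 2,4-bis(benzyloxy)-3-iodo-5-methoxy-1-[2-(methylsulfanyl)-2-(methylsulfinyl)ethenyl]benzene (alkene isomers; racemic at sulfur)
Conditions: CH3S(O)CH2SCH3, benzyltrimethylammonium hydroxide (cat.), THF, reflux
Reagents that add atoms: methyl (methylsulfinyl)methyl sulfide, CSCS(C)=O
Why: Knoevenagel-type condensation of the sulfoxide-stabilized carbanion with a non-enolizable aldehyde (first stage of the Ogura–Tsuchihashi arylacetate synthesis); aryl iodide and benzyl ethers are inert to the catalytic base.

Step 4
Reactants: 4 2,4-bis(benzyloxy)-3-iodo-5-methoxy-1-[2-(methylsulfanyl)-2-(methylsulfinyl)ethenyl]benzene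
Product: 5 methyl 2-[2,4-bis(benzyloxy)-3-iodo-5-methoxyphenyl]acetate
Conditions: HCl (from AcCl), CH3OH, rt → 40 °C
Reagents that add atoms: methanol, CO
Why: Acid-catalysed methanolysis of the ketene dithioacetal S-oxide to the arylacetate (second stage of the Ogura–Tsuchihashi synthesis); the acid is used here, before the acid-sensitive side chain exists, and aryl benzyl ethers tolerate methanolic HCl at this temperature.

Step 5
Reactants: 6 2-methylbut-3-en-2-ol
Product: 7 tert-butyl(dimethyl)[(2-methylbut-3-en-2-yl)oxy]silane
Conditions: TBSOTf, 2,6-lutidine, CH2Cl2, 0 °C → rt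
Reagents that add atoms: tert-butyldimethylsilyl trifluoromethanesulfonate, CC(C)(C)[Si](C)(C)OS(=O)(=O)C(F)(F)F
Why: Silylation of a hindered tertiary alcohol needs the silyl triflate; the lutidine buffer keeps the tertiary allylic centre from ionizing.

Step 6
Reactants: 5 methyl 2-[2,4-bis(benzyloxy)-3-iodo-5-methoxyphenyl]acetate; 7 tert-butyl(dimethyl)[(2-methylbut-3-en-2-yl)oxy]silane
Product: 9 methyl 2-Ar-acetate, via alkylborane 8 (not isolated)
Conditions: 7, 9-BBN, THF, rt; then 5, Pd(OAc)2, SPhos, aq. K3PO4, THF, 60 °C
Reagents that add atoms: none
Why: Anti-Markovnikov hydroboration of the monosubstituted alkene followed by B-alkyl Suzuki–Miyaura coupling; the electron-rich biaryl phosphine is chosen for oxidative addition and reductive elimination at the doubly ortho-substituted iodide, and the chain arrives complete and protected.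

Step 7
Reactants: 9 methyl 2-Ar-acetate; 10 methyl formate
Product: 12 methyl (2E)-2-Ar-3-methoxyprop-2-enoate, via sodium enolate 11 (not isolated)
Conditions: 10, NaH, THF, 0 °C → rt; then (CH3O)2SO2, DMF, rt
Reagents that add atoms: dimethyl sulfate, COS(=O)(=O)OC
Why: Crossed Claisen formylation of the arylacetate, then O-methylation of the enolate by a hard electrophile in a dipolar aprotic medium, the standard entry to β-methoxyacrylates; the E isomer, with methoxyl trans to the ester, is the thermodynamic one.

Step 8
Reactants: 12 methyl (2E)-2-Ar-3-methoxyprop-2-enoate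
Product: 13 (2E)-2-Ar-3-methoxyprop-2-enoic acid
Conditions: LiOH·H2O, THF/CH3OH/H2O, 40 °C; then 1 M HCl to pH 4, 0 °C
Reagents that add atoms: lithium hydroxide, [Li+].[OH-]
Why: Saponification; the β-methoxyacrylate is a vinylogous carbonate that resists conjugate displacement under mild hydroxide, and the tertiary silyl ether and benzyl ethers survive the base and the brief cold acidification.

Step 9
Reactants: 13 (2E)-2-Ar-3-methoxyprop-2-enoic acid; 14 methyl 3,5-dioxohexanoate
Product: 17 methyl 3-(5-Ar-2-methyl-4-oxo-4H-pyran-3-yl)-3-oxopropanoate, via acid chloride 15 (not isolated), via triketone 16 (not isolated)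
Conditions: 1-chloro-N,N,2-trimethylprop-1-en-1-amine, CH2Cl2, 0 °C → rt; then 14, MgCl2, pyridine, CH2Cl2, 0 °C → rt; then AcOH, 40 °C
Reagents that add atoms: none
Why: The α-chloroenamine makes the acid chloride under neutral conditions, and the magnesium chelate of the 1,3-diketone of 14 is acylated on carbon at C4 (soft enolization with MgCl2 and amine). The acetyl enol oxygen of the triacylmethane then adds to the methoxyvinyl carbon and methanol is lost (6-endo addition–elimination) under mild acid, which closes the pyranone. Closure through the other enol oxygen or acylation at C2 of 14 would give isomeric pyranones that fold to the same chromone in step 10.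

Step 10
Reactants: 17 methyl 3-(5-Ar-2-methyl-4-oxo-4H-pyran-3-yl)-3-oxopropanoate
Product: 18 3-Ar-5,7-dihydroxy-4H-chromen-4-one
Conditions: KOC(CH3)3 (3 equiv), THF/t-BuOH 10:1 (0.02 M), 0 → 40 °C, Ar; then AcOH
Reagents that add atoms: none
Why: Proposed new method: excess KOC(CH3)3 removes first the ketoester proton at C6 and then a proton of the 2-methyl group (future C8), whose acidity is vinylogous through C8a=C4a to the C4 and C5 carbonyls; the C8 terminus of this dienolate adds to the ester carbonyl C7 of the neighbouring arm, methoxide is expelled, and the pyranone-fused cyclohexenedione tautomerizes at once to the resorcinol, whose phenoxide is the irreversible sink. The closest known reaction type is the biomimetic Claisen cyclization of 3,5,7-triketo esters and of pyrone-masked polyketides to acylphloroglucinols and resorcinols under alkoxide or magnesium alkoxide, where the ester α-position is likewise enolized. Ring A closes in the 6-(enolendo)-exo-trig mode, which is allowed and is helped by the cis disposition of methyl group and arm on the C4a=C8a double bond. No stereocentre is formed. The selectivity needed is carbon acylation by the methyl carbanion in preference to any reaction of the more acidic ketoester enolate and to nucleophilic opening of the pyranone. The substrate secures the first because, while the pyranone is closed, C7–C8 is the only ring-forming C–C bond within reach (C6 cannot span to C2, which lies para to C4a), and the base secures the second because the bulky alkoxide does not add to C2 and the dianion is no longer a Michael acceptor. Methoxide is deliberately not used as the base: it would open the pyranone to the acyclic triketone, in which the ketoester carbanion can close onto the methoxyvinyl carbon and give a biaryl salicylate. High dilution suppresses intermolecular conjugate addition, and the benzyl ethers and the tertiary silyl ether are inert to the base.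

Step 11
Reactants: 18 3-Ar-5,7-dihydroxy-4H-chromen-4-one
Product: 19 3-[2,4-bis(benzyloxy)-3-(3-hydroxy-3-methylbutyl)-5-methoxyphenyl]-5,7-dihydroxy-4H-chromen-4-one
Conditions: Bu4NF (5 equiv), THF, 50 °C
Reagents that add atoms: none
Why: Fluoride-induced cleavage of the Si–O bond; it is done while O2' and O4' are benzylated, so the freed alcohol has no phenol to cyclize onto and the basic medium meets no oxidizable ring B phenoxide, while the 7-phenoxide formed in the flask shields the chromone from nucleophilic opening.

Step 12
Reactants: 19 3-[2,4-bis(benzyloxy)-3-(3-hydroxy-3-methylbutyl)-5-methoxyphenyl]-5,7-dihydroxy-4H-chromen-4-one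
Product: 20 3-[2,4-dihydroxy-3-(3-hydroxy-3-methylbutyl)-5-methoxyphenyl]-5,7-dihydroxy-4H-chromen-4-one
Conditions: H2 (1 atm), 10% Pd/C, EtOAc/CH3OH, rt
Reagents that add atoms: none
Why: Neutral heterogeneous hydrogenolysis of the two aryl benzyl ethers, the one unmasking that exposes the phenol/tertiary alcohol pair to neither acid nor base; aryl benzyl ethers should cleave well before the chromone C2=C3 bond is saturated, so the reaction is stopped at full debenzylation.

**Compound list**

1 | 2,4-dihydroxy-5-methoxybenzaldehyde | COc1cc(C=O)c(O)cc1O | starting material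
2 | 2,4-dihydroxy-3-iodo-5-methoxybenzaldehyde | COc1cc(C=O)c(O)c(I)c1O | intermediate
3 | 2,4-bis(benzyloxy)-3-iodo-5-methoxybenzaldehyde | COc1cc(C=O)c(OCc2ccccc2)c(I)c1OCc1ccccc1 | intermediate
4 | 2,4-bis(benzyloxy)-3-iodo-5-methoxy-1-[2-(methylsulfanyl)-2-(methylsulfinyl)ethenyl]benzene (expected as alkene isomers; racemic at sulfur) | COc1cc(C=C(SC)S(C)=O)c(OCc2ccccc2)c(I)c1OCc1ccccc1 | intermediate
5 | methyl 2-[2,4-bis(benzyloxy)-3-iodo-5-methoxyphenyl]acetate | COC(=O)Cc1cc(OC)c(OCc2ccccc2)c(I)c1OCc1ccccc1 | intermediate
6 | 2-methylbut-3-en-2-ol | C=CC(C)(C)O | starting material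
7 | tert-butyl(dimethyl)[(2-methylbut-3-en-2-yl)oxy]silane | C=CC(C)(C)O[Si](C)(C)C(C)(C)C | intermediate
8 | 9-(3-{[tert-butyl(dimethyl)silyl]oxy}-3-methylbutyl)-9-borabicyclo[3.3.1]nonane | CC(C)(CCB1C2CCCC1CCC2)O[Si](C)(C)C(C)(C)C | intermediate (not isolated)
9 | methyl 2-[2,4-bis(benzyloxy)-3-(3-{[tert-butyl(dimethyl)silyl]oxy}-3-methylbutyl)-5-methoxyphenyl]acetate | COC(=O)Cc1cc(OC)c(OCc2ccccc2)c(CCC(C)(C)O[Si](C)(C)C(C)(C)C)c1OCc1ccccc1 | intermediate
10 | methyl formate | COC=O | starting material
11 | sodium 2-Ar-3-methoxy-3-oxoprop-1-en-1-olate (enolate geometry not fixed) | COC(=O)C(=C[O-])c1cc(OC)c(OCc2ccccc2)c(CCC(C)(C)O[Si](C)(C)C(C)(C)C)c1OCc1ccccc1.[Na+] | intermediate (not isolated)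
12 | methyl (2E)-2-Ar-3-methoxyprop-2-enoate | CO/C=C(/C(=O)OC)c1cc(OC)c(OCc2ccccc2)c(CCC(C)(C)O[Si](C)(C)C(C)(C)C)c1OCc1ccccc1 | intermediate
13 | (2E)-2-Ar-3-methoxyprop-2-enoic acid | CO/C=C(/C(=O)O)c1cc(OC)c(OCc2ccccc2)c(CCC(C)(C)O[Si](C)(C)C(C)(C)C)c1OCc1ccccc1 | intermediate
14 | methyl 3,5-dioxohexanoate | CC(=O)CC(=O)CC(=O)OC | starting material
15 | (2E)-2-Ar-3-methoxyprop-2-enoyl chloride | CO/C=C(/C(Cl)=O)c1cc(OC)c(OCc2ccccc2)c(CCC(C)(C)O[Si](C)(C)C(C)(C)C)c1OCc1ccccc1 | intermediate (not isolated)
16 | methyl (6E)-4-acetyl-6-Ar-7-methoxy-3,5-dioxohept-6-enoate (drawn as the triketo tautomer; enolized at C4) | CO/C=C(/C(=O)C(C(C)=O)C(=O)CC(=O)OC)c1cc(OC)c(OCc2ccccc2)c(CCC(C)(C)O[Si](C)(C)C(C)(C)C)c1OCc1ccccc1 | intermediate (not isolated)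
17 | methyl 3-(5-Ar-2-methyl-4-oxo-4H-pyran-3-yl)-3-oxopropanoate | COC(=O)CC(=O)c1c(C)occ(-c2cc(OC)c(OCc3ccccc3)c(CCC(C)(C)O[Si](C)(C)C(C)(C)C)c2OCc2ccccc2)c1=O | intermediate
18 | 3-Ar-5,7-dihydroxy-4H-chromen-4-one | COc1cc(-c2coc3cc(O)cc(O)c3c2=O)c(OCc2ccccc2)c(CCC(C)(C)O[Si](C)(C)C(C)(C)C)c1OCc1ccccc1 | intermediate
19 | 3-[2,4-bis(benzyloxy)-3-(3-hydroxy-3-methylbutyl)-5-methoxyphenyl]-5,7-dihydroxy-4H-chromen-4-one | COc1cc(-c2coc3cc(O)cc(O)c3c2=O)c(OCc2ccccc2)c(CCC(C)(C)O)c1OCc1ccccc1 | intermediate
20 | 3-[2,4-dihydroxy-3-(3-hydroxy-3-methylbutyl)-5-methoxyphenyl]-5,7-dihydroxy-4H-chromen-4-one | COc1cc(-c2coc3cc(O)cc(O)c3c2=O)c(O)c(CCC(C)(C)O)c1O | target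

**Step count and risk**

Total: 12 steps. Longest linear sequence: 11 steps (1 → 20 through steps 1–4 and 6–12); step 5 is a one-step side branch.

Step 10 (key step, new method). Three processes may defeat it:
- Failure of ring closure: the ester carbonyl is deactivated once its α-position is enolized, so the dianion may not close below the temperature at which it decomposes.
- Pyranone opening: the methoxide set free as the reaction proceeds may open the pyranone of unreacted material and unlock other foldings to biaryls.
- Intermolecular conjugate addition: the ketoester enolate of one molecule may add to the pyranone CH of another.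

Fallback by known chemistry, setting out from 3 and returning at 20: 3 is coupled with borane 8 under the conditions of step 6 to give 2,4-bis(benzyloxy)-3-(3-{[tert-butyl(dimethyl)silyl]oxy}-3-methylbutyl)-5-methoxybenzaldehyde F1. Claisen–Schmidt condensation of F1 with commercial 1-[2,4-bis(benzyloxy)-6-hydroxyphenyl]ethanone (KOH, EtOH/THF) gives the (E)-chalcone F2. Oxidative 1,2-aryl migration with Tl(NO3)3 in CH3OH/HC(OCH3)3 gives the 2-aryl-3,3-dimethoxypropan-1-one F3. Brief treatment with dilute methanolic HCl closes ring C to 3-Ar-5,7-bis(benzyloxy)-4H-chromen-4-one F4. Bu4NF then gives the tertiary alcohol F5, and hydrogenolysis over Pd/C gives 20.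

Step 9. Acylation may go to the wrong site (oxygen, or C2 of 14), and 14 may lactonize to a 4-hydroxy-2-pyranone before it is acylated; both would erode the supply of 17. Fallback, setting out from 13 and returning at 17: acid chloride 15, made as in step 9, acylates allyl acetoacetate (MgCl2, pyridine), which has a single acidic site, and acid closure gives allyl 5-Ar-2-methyl-4-oxo-4H-pyran-3-carboxylate F6. Deallylation with Pd(PPh3)4 and morpholine gives 5-Ar-2-methyl-4-oxo-4H-pyran-3-carboxylic acid F7. Activation of F7 with 1,1'-carbonyldiimidazole and treatment with the magnesium salt of monomethyl malonate (Masamune–Brooks homologation) gives 17.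

Step 6. Transmetalation and reductive elimination at the iodide flanked by two benzyloxy groups may be slow, so that protodeiodination or partial ester hydrolysis wins. Fallback, setting out from 5 and returning at 9: Sonogashira coupling of 5 with 2-methylbut-3-yn-2-ol (PdCl2(PPh3)2, CuI, Et3N) gives methyl 2-[2,4-bis(benzyloxy)-3-(3-hydroxy-3-methylbut-1-yn-1-yl)-5-methoxyphenyl]acetate F8. Hydrogenation over PtO2, which leaves aryl benzyl ethers alone, gives methyl 2-[2,4-bis(benzyloxy)-3-(3-hydroxy-3-methylbutyl)-5-methoxyphenyl]acetate F9. Silylation with TBSOTf and 2,6-lutidine gives 9.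

Step 12. Selectivity may be lost between hydrogenolysis of the benzyl C–O bonds and saturation of C2=C3, giving the isoflavanone. Fallback, setting out from 18 and returning at 20: the benzyl ethers are removed from 18 with BCl3 and pentamethylbenzene at −78 °C, while the tertiary alcohol is still silylated and so cannot ionize toward the freed phenols. This gives 3-[3-(3-{[tert-butyl(dimethyl)silyl]oxy}-3-methylbutyl)-2,4-dihydroxy-5-methoxyphenyl]-5,7-dihydroxy-4H-chromen-4-one F10. Desilylation of F10 with Bu4NF buffered by AcOH under argon gives 20.

**Further compounds**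

F1 | step 10 | 2,4-bis(benzyloxy)-3-(3-{[tert-butyl(dimethyl)silyl]oxy}-3-methylbutyl)-5-methoxybenzaldehyde | COc1cc(C=O)c(OCc2ccccc2)c(CCC(C)(C)O[Si](C)(C)C(C)(C)C)c1OCc1ccccc1
F2 | step 10 | (2E)-3-Ar-1-[2,4-bis(benzyloxy)-6-hydroxyphenyl]prop-2-en-1-one | COc1cc(/C=C/C(=O)c2c(O)cc(OCc3ccccc3)cc2OCc2ccccc2)c(OCc2ccccc2)c(CCC(C)(C)O[Si](C)(C)C(C)(C)C)c1OCc1ccccc1
F3 | step 10 | 2-Ar-1-[2,4-bis(benzyloxy)-6-hydroxyphenyl]-3,3-dimethoxypropan-1-one (racemic) | COc1cc(C(C(OC)OC)C(=O)c2c(O)cc(OCc3ccccc3)cc2OCc2ccccc2)c(OCc2ccccc2)c(CCC(C)(C)O[Si](C)(C)C(C)(C)C)c1OCc1ccccc1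
F4 | step 10 | 3-Ar-5,7-bis(benzyloxy)-4H-chromen-4-one | COc1cc(-c2coc3cc(OCc4ccccc4)cc(OCc4ccccc4)c3c2=O)c(OCc2ccccc2)c(CCC(C)(C)O[Si](C)(C)C(C)(C)C)c1OCc1ccccc1
F5 | step 10 | 5,7-bis(benzyloxy)-3-[2,4-bis(benzyloxy)-3-(3-hydroxy-3-methylbutyl)-5-methoxyphenyl]-4H-chromen-4-one | COc1cc(-c2coc3cc(OCc4ccccc4)cc(OCc4ccccc4)c3c2=O)c(OCc2ccccc2)c(CCC(C)(C)O)c1OCc1ccccc1
F6 | step 9 | allyl 5-Ar-2-methyl-4-oxo-4H-pyran-3-carboxylate | C=CCOC(=O)c1c(C)occ(-c2cc(OC)c(OCc3ccccc3)c(CCC(C)(C)O[Si](C)(C)C(C)(C)C)c2OCc2ccccc2)c1=O
F7 | step 9 | 5-Ar-2-methyl-4-oxo-4H-pyran-3-carboxylic acid | OC(=O)c1c(C)occ(-c2cc(OC)c(OCc3ccccc3)c(CCC(C)(C)O[Si](C)(C)C(C)(C)C)c2OCc2ccccc2)c1=O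
F8 | step 6 | methyl 2-[2,4-bis(benzyloxy)-3-(3-hydroxy-3-methylbut-1-yn-1-yl)-5-methoxyphenyl]acetate | COC(=O)Cc1cc(OC)c(OCc2ccccc2)c(C#CC(C)(C)O)c1OCc1ccccc1
F9 | step 6 | methyl 2-[2,4-bis(benzyloxy)-3-(3-hydroxy-3-methylbutyl)-5-methoxyphenyl]acetate | COC(=O)Cc1cc(OC)c(OCc2ccccc2)c(CCC(C)(C)O)c1OCc1ccccc1
F10 | step 12 | 3-[3-(3-{[tert-butyl(dimethyl)silyl]oxy}-3-methylbutyl)-2,4-dihydroxy-5-methoxyphenyl]-5,7-dihydroxy-4H-chromen-4-one | COc1cc(-c2coc3cc(O)cc(O)c3c2=O)c(O)c(CCC(C)(C)O[Si](C)(C)C(C)(C)C)c1O
A1 | alternative 1 | 1-[2,4-bis(benzyloxy)-6-(formyloxy)phenyl]-2-[2,4-bis(benzyloxy)-5-methoxy-3-(3-methyl-3-[(triethylsilyl)oxy]butyl)phenyl]-2-(triphenylphosphoranylidene)ethanone | O=COc1cc(OCc2ccccc2)cc(OCc2ccccc2)c1C(=O)C(=P(c1ccccc1)(c1ccccc1)c1ccccc1)c1cc(OC)c(OCc2ccccc2)c(CCC(C)(C)O[Si](CC)(CC)CC)c1OCc1ccccc1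
A2 | alternative 1 | 5,7-bis(benzyloxy)-3-[2,4-bis(benzyloxy)-5-methoxy-3-(3-methyl-3-[(triethylsilyl)oxy]butyl)phenyl]-4H-chromen-4-one | COc1cc(-c2coc3cc(OCc4ccccc4)cc(OCc4ccccc4)c3c2=O)c(OCc2ccccc2)c(CCC(C)(C)O[Si](CC)(CC)CC)c1OCc1ccccc1
A3 | alternative 2 | pentacarbonyl{(2Z)-1-methoxy-2-(methoxymethoxy)-6-methyl-6-[(triethylsilyl)oxy]hept-2-en-1-ylidene}chromium | COC(=[Cr](=C=O)(=C=O)(=C=O)(=C=O)=C=O)/C(OCOC)=C/CCC(C)(C)O[Si](CC)(CC)CC
A4 | alternative 2 | 5,7-bis(benzyloxy)-3-ethynyl-4H-chromen-4-one | C#Cc1coc2cc(OCc3ccccc3)cc(OCc3ccccc3)c2c1=O
A5 | alternative 2 | 5,7-bis(benzyloxy)-3-[2-hydroxy-5-methoxy-4-(methoxymethoxy)-3-(3-methyl-3-[(triethylsilyl)oxy]butyl)phenyl]-4H-chromen-4-one | COc1cc(-c2coc3cc(OCc4ccccc4)cc(OCc4ccccc4)c3c2=O)c(O)c(CCC(C)(C)O[Si](CC)(CC)CC)c1OCOC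
A6 | alternative 3 | 3,5-bis(benzyloxy)-2-(trimethylsilyl)phenyl trifluoromethanesulfonate | C[Si](C)(C)c1c(OCc2ccccc2)cc(OCc2ccccc2)cc1OS(=O)(=O)C(F)(F)F
A7 | alternative 3 | 3,5-bis(benzyloxy)benzyne | C1#CC(OCc2ccccc2)=CC(OCc2ccccc2)=C1
A8 | alternative 3 | methyl 2-Ar-3-hydroxyprop-2-enoate (enol form; geometry not fixed) | COC(=O)C(=CO)c1cc(OC)c(OCc2ccccc2)c(CCC(C)(C)O[Si](C)(C)C(C)(C)C)c1OCc1ccccc1
A9 | alternative 3 | 3-Ar-5,7-bis(benzyloxy)-4H-chromen-4-one | COc1cc(-c2coc3cc(OCc4ccccc4)cc(OCc4ccccc4)c3c2=O)c(OCc2ccccc2)c(CCC(C)(C)O[Si](C)(C)C(C)(C)C)c1OCc1ccccc1
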